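The earlier runs and the new flask are simulated with made-up constants, noise included.

The side product shows whether the dawn flask is still moving at 25 h.

all flasks: substrate 0.19 M; partner 0.285 M

|  | reagent | remark | time |
|---|---|---|---|
| dawn | 0.20 M | the very flask that is asked about, followed so far |  |
| midnight | 0.30 M | run made earlier |  |
| flask | 0.200 M |  | 25 h |

| run | time / h | substrate / % | target / % | side product / % |
|---|---|---|---|---|
| dawn | 1.00 | 93.6 | 0.4 | 0 |
| dawn | 2.00 | 90.1 | 0.1 | 0 |
| dawn | 3.00 | 88.0 | 2.7 | 1.0 |
| dawn | 4.00 | 87.2 | 4.1 | 0.8 |
| dawn | 5.00 | 85.7 | 4.7 | 3.4 |
| midnight | 1.33 | 87.8 | 1.8 | 0 |
| midnight | 2.50 | 82.2 | 3.3 | 1.1 |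
| midnight | 5.00 | 74.8 | 9.1 | 4.1 |
| midnight | 10.0 | 68.1 | 11.5 | 15.6 |
| midnight | 20.0 | 58.0 | 6.2 | 32.5 |

(standard deviation of a reading: 0.5 percentage points)

- a species is counted by the substrate in it: one side product counts as two
- the earlier runs were read with a standard deviation of 0.5 percentage points
- the reaction counts as stopped when no species that holds the substrate changes by six tenths of a point or more over the second half of the time

* which holds at 25 h: what has brought the reaction to rest, or that it has not come to rest (the partner has run out first / all of the substrate has reacted / it is still moving)
* part of the substrate gone at 25 h
* the target standing at 25 h, as a percentage of the substrate charged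
* the side product standing at 25 h, as a percentage of the substrate charged

In the midnight run the target falls after 10.0 h while the side product climbs, as if target were meeting substrate. A rate for such a meeting can be read by replacing each curve over a stretch with its mean: divide the side product gained by mean target, mean substrate and the hours. From 10.0 h to 20.0 h the quotient reads 0.303 /h. This is the drain constant, the side product gained per hour for each unit of target times substrate, all as fractions of the substrate charged. The earlier midnight stretch reads 0.313 /h, and the noisier dawn stretch from 3.00 h to 5.00 h reads 0.373 /h.

Substrate changes slowly, so target decays in a pseudo-first-order way. A side product counts as two, so target loses one point for every two gained, and its lifetime in the dawn flask is 7.71 h. That is shorter than the last 12.5 h. Even if no target were fed after 5.00 h, my reckoning gives the side product 2.9 percentage points over those hours, beyond the stopping margin. I expect a flask still moving.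

The forecast agrees: it is still moving, with 28% gone (24% to 32%), target 3% (1.5% to 5.5%) and side product 25% (20% to 29%). It steps the flask forward by hand, not from my floor, and concludes “so the reaction is still moving”.

    substrate + reagent → open intermediate (k = 0.563 /M/h)
    reagent + partner → second intermediate (k = 3.78 /M/h)
    open intermediate + second intermediate → target (k = 1.22 /M/h)
    2 open intermediate → homo product (k = 0.786 /M/h)
    substrate + target → side product (k = 0.775 /M/h)

The flask gives it is still moving, with 23.5% gone, target 1.67% and side product 20.6%, so the forecast holds within its tolerance. Reagent stands at 0%, and target is made at 0.149 of the rate at which it is used. Over the last 12.5 h the drain constant with mean curves gives 9.4 points, against 8.8 points gained, a gap of 0.60 points that holds the error of the means together with that of the constant as read.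

The same flask read at 6.0 h: from 2.60% at 5.00 h, the drain constant gives 3.79%. The computed side product there is 3.76%.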